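**Plan**

- Retrosynthetic cuts: C12–C13 (alkyl–alkenyl coupling) separates a C9‑vinyl decalin from an (E,E,E)-iodotrienol; C11=C12 and C9=C11 lead back to a C9 ketone; C8–O leads back to a Δ7 enone; C3–C4 opens ring A; C10–CH3 and C10–C1 lead back to (R)-carvone.
- Forward order: the carvone ring is ring B (C5–C10 with the C8 methyl and the C9 carbonyl). C10 receives methyl and a three-carbon arm (C1–C3), ring A closes through C3–C4, then C8–OH, C11 and C12 are added, the chain is joined at C12–C13, and C3 and C23 are oxidised last.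
- Enabling feature: C4 with its two methyls lies between ring-fusion carbon C5 and the C3 carbonyl of ring A. C5 plus C4(CH3)2 is C5 plus the isopropenyl group of carvone, so hydrogen-atom transfer to the isopropenyl CH2 gives the tertiary C4 radical that attacks a C3 aldehyde.
- Stereochemistry: C5 from (R)-carvone; C10 by allylation anti to isopropenyl; C8 by α‑face enolate hydroxylation anti to the axial C10 methyl; C9 by α‑face hydroboration; the three E alkenes from (E)-geranylacetone, syn‑carboalumination and E‑selective allylic oxidation, kept by a stereoretentive coupling.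

Key step: step 5

**Remarks**

- Ring carbons are numbered C1–C10 as in drimane and labdane (C4 bears two methyls, C10 the angular methyl, C8 a methyl, C9 the side chain). Side-chain carbons run C11–C23 from C9 to the carboxyl carbon. α is the face opposite the C10 methyl.
- The C3 alcohol from step 5 is drawn as the expected 3β epimer; either epimer converges at the C3 ketone in step 19.
- (E)-Geranylacetone is taken as the commercially available single E isomer.

**Route**

Step 1
Reactants: 1 (R)-(−)-carvone; 2 iodomethane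
Product: 4 (5R)-2,6-dimethyl-5-(prop-1-en-2-yl)cyclohex-2-en-1-one (6-methylcarvone; C6 epimers), via lithium dienolate of carvone 3 (not isolated)
Conditions: LiN(i-Pr)2, THF, −78 °C; MeI, −78 → −20 °C
Reagents that add atoms: iodomethane CI
Why: Kinetic deprotonation gives the cross-conjugated α′-enolate, which is C-methylated (enolate alkylation); the C6 configuration does not matter because this centre is enolised again in step 2.

Step 2
Reactants: 4 6-methylcarvone; 5 allyl bromide
Product: 7 (5S,6S)-2,6-dimethyl-6-(prop-2-en-1-yl)-5-(prop-1-en-2-yl)cyclohex-2-en-1-one (allyl trans to isopropenyl), via lithium enolate of 6-methylcarvone 6 (not isolated)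
Conditions: LiN(i-Pr)2, THF, −78 → 0 °C; allyl bromide, DMPU, −78 °C → rt
Reagents that add atoms: allyl bromide C=CCBr
Why: The tetrasubstituted enolate should be alkylated on the face opposite the neighbouring isopropenyl group (diastereoselective enolate alkylation), which puts allyl trans and methyl cis to isopropenyl and fixes the quaternary C10 centre.

Step 3
Reactants: 7 allyl ketone
Product: 9 (5S,6S)-6-(3-hydroxypropyl)-2,6-dimethyl-5-(prop-1-en-2-yl)cyclohex-2-en-1-one, via alkylbis(3-methylbutan-2-yl)borane 8 (not isolated)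
Conditions: disiamylborane (from BH3·THF and 2-methyl-2-butene), THF, 0 °C; then NaBO3·4H2O, H2O, rt
Reagents that add atoms: sodium perborate [Na+].[O-]OB=O
Why: Disiamylborane adds to a monosubstituted alkene much faster than to a 1,1-disubstituted alkene beside a quaternary carbon or to a hindered enone, and perborate oxidises the borane without epoxidising the enone (anti-Markovnikov hydroboration–oxidation).

Step 4
Reactants: 9 primary alcohol
Product: 10 3-[(1S,6S)-1,3-dimethyl-2-oxo-6-(prop-1-en-2-yl)cyclohex-3-en-1-yl]propanal (oxopropyl trans to isopropenyl)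
Conditions: Dess–Martin periodinane, CH2Cl2, 0 °C → rt
Reagents that add atoms: none
Why: Dess–Martin oxidation of a primary alcohol stops at the aldehyde under neutral conditions and leaves the alkene and the enone untouched.

Step 5
Reactants: 10 enone aldehyde
Product: 11 3β-hydroxy-11-nordrim-7-en-9-one [(4aS,6S,8aS)-6-hydroxy-2,5,5,8a-tetramethyl-4a,5,6,7,8,8a-hexahydronaphthalen-1(4H)-one]
Conditions: Fe(acac)3 (0.5 equiv), PhSiH3 (2.5 equiv), EtOH (degassed), 60 °C
Reagents that add atoms: none
Why: An iron hydride formed from Fe(acac)3 and PhSiH3 transfers a hydrogen atom to the CH2 terminus of the isopropenyl group, the tertiary C4 radical adds to the tethered aldehyde carbon C3, and the alkoxy radical is reduced by divalent iron to the alkoxide, which ethanol protonates (hydrogen-atom-transfer-initiated reductive radical cyclisation onto a carbonyl group; the closest known cases are iron-hydride cyclisations of alkene-tethered ketones and iron-hydride additions of alkenes to aldehydes). Ring A closes 6-exo-trig on the C=O bond by forming C3–C4. C3 is the only new stereocentre; a chair transition state with the C–O bond equatorial should favour the 3β alcohol, and either epimer serves because C3 becomes a ketone in step 19. C5 and C10 are already fixed and C4 carries two identical methyls, so the trans ring fusion is not at stake. The step needs hydrogen-atom transfer to the electron-rich 1,1-disubstituted alkene rather than to the electron-poor trisubstituted enone alkene, which the nucleophilic character of the iron hydride should secure, and it needs reduction of the alkoxy radical to outrun β-scission back to the tertiary radical, which the iron-bound reduction and irreversible protonation should provide.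

Step 6
Reactants: 11 hydroxy enone
Product: 12 3β-(triethylsilyloxy)-11-nordrim-7-en-9-one
Conditions: Et3SiCl, imidazole, DMF, rt
Reagents that add atoms: chlorotriethylsilane CC[Si](Cl)(CC)CC
Why: Silylation of the equatorial secondary alcohol (silyl ether protection) masks O3 so that it cannot quench the enolate and organolithium reagents of the next steps.

Step 7
Reactants: 12 silyl ether enone
Product: 14 8α-hydroxy-3β-(triethylsilyloxy)-11-nordriman-9-one (8β-methyl), via lithium C8–C9 enolate 13 (not isolated)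
Conditions: LiB(s-Bu)3H, THF, −78 °C; then 2-(benzenesulfonyl)-3-phenyloxaziridine, −78 → −40 °C; aq. NH4Cl
Reagents that add atoms: 2-(benzenesulfonyl)-3-phenyloxaziridine O=S(=O)(N1OC1c1ccccc1)c1ccccc1
Why: The hindered borohydride reduces the β-unsubstituted enone 1,4 as it does carvone, and the C8=C9 enolate should be hydroxylated by the oxaziridine (Davis oxidation) on the α face, away from the axial C10 methyl that stands 1,3 to C8, which sets 8α-OH and 8β-CH3.

Step 8
Reactants: 14 α-hydroxy ketone
Product: 15 9α-[(trimethylsilyl)methyl]-3β-(triethylsilyloxy)-11-nordrimane-8α,9β-diol (C9 configuration expected from α attack, inconsequential)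
Conditions: Me3SiCH2Li (excess), CeCl3, THF, −78 → 0 °C; H2O
Reagents that add atoms: (trimethylsilyl)methyllithium [Li]C[Si](C)(C)C
Why: The small, weakly basic organocerium species from Me3SiCH2Li and CeCl3 adds to the non-enolisable ketone flanked by two quaternary carbons where a phosphorus ylide would not (addition half of a Peterson olefination), and the new C9 centre is destroyed in step 9.

Step 9
Reactants: 15 β-hydroxysilane
Product: 16 3β-(triethylsilyloxy)drim-9(11)-en-8α-ol
Conditions: KH, THF, 0 °C → rt
Reagents that add atoms: none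
Why: The potassium C9 alkoxide undergoes syn elimination of silanolate (Peterson elimination) and can give only the exocyclic C9=C11 alkene.

Step 10
Reactants: 16 tertiary allylic alcohol
Product: 17 3β,8α-bis(triethylsilyloxy)drim-9(11)-ene
Conditions: Et3SiOTf, 2,6-lutidine, CH2Cl2, −78 → 0 °C
Reagents that add atoms: triethylsilyl trifluoromethanesulfonate CC[Si](CC)(CC)OS(=O)(=O)C(F)(F)F
Why: The silyl triflate is reactive enough for the hindered tertiary alcohol (silyl ether protection), and masking O8 prevents retro-aldol cleavage or elimination once C11 is an aldehyde.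

Step 11
Reactants: 17 exocyclic alkene
Product: 19 3β,8α-bis(triethylsilyloxy)driman-11-ol (9α-H), via C11 monoalkylborane 18 (not isolated)
Conditions: BH3·THF, THF, 0 °C → rt; then NaOH, H2O2, 0 °C → rt
Reagents that add atoms: hydrogen peroxide OO
Why: Borane places boron on C11 and hydrogen on C9 from the α face, because the β face is blocked by the axial methyls on C8 and C10, which sets 9α-H (hydroboration–oxidation).

Step 12
Reactants: 19 primary alcohol
Product: 20 3β,8α-bis(triethylsilyloxy)driman-11-al
Conditions: Dess–Martin periodinane, pyridine, CH2Cl2, 0 °C → rt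
Reagents that add atoms: none
Why: Buffered Dess–Martin oxidation gives the aldehyde without acid that could cleave the silyl ethers, and the equatorial 9β-formyl group is the stable epimer.

Step 13
Reactants: 20 aldehyde
Product: 21 9β-ethenyl-3β,8α-bis(triethylsilyloxy)-11-nordrimane (C11=C12 vinyl group, 9α-H)
Conditions: Ph3PCH3Br, KN(SiMe3)2, THF, 0 °C; then 20, −78 °C → rt
Reagents that add atoms: methyltriphenylphosphonium bromide C[P+](c1ccccc1)(c1ccccc1)c1ccccc1.[Br-]
Why: Wittig methylenation of the aldehyde should be faster than enolisation at the hindered C9–H and installs the C11=C12 vinyl group.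

Step 14
Reactants: 22 (E)-geranylacetone
Product: 26 (5E)-6,10-dimethylundeca-5,9-dien-1-yne, via lithium enolate of geranylacetone 23 (not isolated), via enol diethyl phosphate 24 (not isolated), via lithium acetylide 25 (not isolated)
Conditions: LiN(i-Pr)2, THF, −78 °C; ClP(O)(OEt)2, −78 °C → rt; LiN(i-Pr)2 (2.3 equiv), −78 °C → rt; H2O
Reagents that add atoms: none
Why: Kinetic enolisation on the methyl side, O-phosphorylation and base-induced elimination turn the methyl ketone into the terminal alkyne without touching the E alkene (enol phosphate elimination).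

Step 15
Reactants: 26 terminal alkyne
Product: 28 (1E,5E)-1-iodo-2,6,10-trimethylundeca-1,5,9-triene, via alkenyldimethylalane 27 (not isolated)
Conditions: AlMe3, Cp2ZrCl2 (cat.), CH2Cl2, 0 °C → rt; then iodine, THF, −30 → 0 °C
Reagents that add atoms: trimethylaluminium C[Al](C)C; iodine [I][I]
Why: Zirconium-catalysed methylalumination adds methyl and aluminium syn across the alkyne with aluminium at the terminus, and iodinolysis with retention gives the E iodoalkene (Negishi carboalumination).

Step 16
Reactants: 28 iodotriene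
Product: 29 (2E,6E,10E)-11-iodo-2,6,10-trimethylundeca-2,6,10-trien-1-ol
Conditions: SeO2 (cat.), t-BuOOH, salicylic acid (cat.), CH2Cl2, 0 °C → rt, stopped at partial conversion
Reagents that add atoms: selenium dioxide O=[Se]=O; tert-butyl hydroperoxide CC(C)(C)OO
Why: Catalytic SeO2 oxidises the E methyl of the terminal trisubstituted alkene (ene reaction then [2,3]-shift), the iodoalkene being deactivated and the internal alkene slower, and gives the E allylic alcohol.

Step 17
Reactants: 21 vinyl decalin; 29 iodotrienol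
Product: 31 (2E,6E,10E)-13-[3β,8α-bis(triethylsilyloxy)-11-nordriman-9β-yl]-2,6,10-trimethyltrideca-2,6,10-trien-1-ol, via B-alkyl-9-BBN 30 (not isolated)
Conditions: 9-BBN, THF, rt; then 29, PdCl2(dppf) (cat.), AsPh3, Cs2CO3, DMF/THF/H2O, rt
Reagents that add atoms: none
Why: 9-BBN adds to the only alkene of 21 with boron on C12, and the B-alkyl Suzuki–Miyaura coupling with the alkenyl iodide forms C12–C13 with retention of the E geometry and tolerates the free alcohol.

Step 18
Reactants: 31 bis(silyl ether)
Product: 32 (2E,6E,10E)-13-[3β,8α-dihydroxy-11-nordriman-9β-yl]-2,6,10-trimethyltrideca-2,6,10-trien-1-ol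
Conditions: HF·pyridine, pyridine, THF, 0 °C → rt
Reagents that add atoms: none
Why: Buffered fluoride cleaves both triethylsilyl ethers (desilylation) without acid strong enough to dehydrate the tertiary alcohol or isomerise the alkenes.

Step 19
Reactants: 32 triol
Product: 33 (2E,6E,10E)-13-[8α-hydroxy-3-oxo-11-nordriman-9β-yl]-2,6,10-trimethyltrideca-2,6,10-trienal
Conditions: Dess–Martin periodinane (3 equiv), pyridine, CH2Cl2, 0 °C → rt
Reagents that add atoms: none
Why: Dess–Martin periodinane oxidises the secondary C3 alcohol to the ketone and the allylic primary alcohol to the E enal, while the tertiary C8 alcohol cannot react.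

Step 20
Reactants: 33 keto enal
Product: 34 (2E,6E,10E)-13-[(1R,2R,4aR,8aS)-2-hydroxy-2,5,5,8a-tetramethyl-6-oxodecahydronaphthalen-1-yl]-2,6,10-trimethyltrideca-2,6,10-trienoic acid (CNP0141897.3)
Conditions: NaClO2, NaH2PO4, 2-methyl-2-butene, t-BuOH/H2O, rt
Reagents that add atoms: sodium chlorite [Na+].[O-]Cl=O
Why: Chlorite oxidises the enal to the acid (Pinnick oxidation) while 2-methyl-2-butene scavenges hypochlorous acid, so the ketone, the tertiary alcohol and the alkene geometry are left untouched.

**Compound list**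

1 | (R)-(−)-carvone | CC1=CC[C@H](CC1=O)C(C)=C | starting material
2 | iodomethane | CI | starting material
3 | lithium dienolate of carvone (C1–OLi, C1=C6) | CC1=CC[C@@H](C(C)=C)C=C1O[Li] | intermediate
4 | (5R)-2,6-dimethyl-5-(prop-1-en-2-yl)cyclohex-2-en-1-one, C6 epimers | CC1=CC[C@@H](C(C)=C)C(C)C1=O | intermediate
5 | allyl bromide | C=CCBr | starting material
6 | lithium enolate of 6-methylcarvone | CC1=CC[C@@H](C(C)=C)C(C)=C1O[Li] | intermediate
7 | (5S,6S)-2,6-dimethyl-6-(prop-2-en-1-yl)-5-(prop-1-en-2-yl)cyclohex-2-en-1-one | O=C1C(C)=CC[C@@H](C(C)=C)[C@]1(C)CC=C | intermediate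
8 | {3-[(1S,6S)-1,3-dimethyl-2-oxo-6-(prop-1-en-2-yl)cyclohex-3-en-1-yl]propyl}bis(3-methylbutan-2-yl)borane | O=C1C(C)=CC[C@@H](C(C)=C)[C@]1(C)CCCB(C(C)C(C)C)C(C)C(C)C | intermediate
9 | (5S,6S)-6-(3-hydroxypropyl)-2,6-dimethyl-5-(prop-1-en-2-yl)cyclohex-2-en-1-one | O=C1C(C)=CC[C@@H](C(C)=C)[C@]1(C)CCCO | intermediate
10 | 3-[(1S,6S)-1,3-dimethyl-2-oxo-6-(prop-1-en-2-yl)cyclohex-3-en-1-yl]propanal | O=C1C(C)=CC[C@@H](C(C)=C)[C@]1(C)CCC=O | intermediate
11 | 3β-hydroxy-11-nordrim-7-en-9-one | O=C1[C@@]2(C)CC[C@H](O)C(C)(C)[C@@H]2CC=C1C | intermediate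
12 | 3β-(triethylsilyloxy)-11-nordrim-7-en-9-one | O=C1[C@@]2(C)CC[C@H](O[Si](CC)(CC)CC)C(C)(C)[C@@H]2CC=C1C | intermediate
13 | lithium C8=C9 enolate of 3β-(triethylsilyloxy)-11-nordriman-9-one | [Li]OC=1[C@@]2(C)CC[C@H](O[Si](CC)(CC)CC)C(C)(C)[C@@H]2CCC=1C | intermediate
14 | 8α-hydroxy-3β-(triethylsilyloxy)-11-nordriman-9-one | O=C1[C@@]2(C)CC[C@H](O[Si](CC)(CC)CC)C(C)(C)[C@@H]2CC[C@@]1(C)O | intermediate
15 | 9α-[(trimethylsilyl)methyl]-3β-(triethylsilyloxy)-11-nordrimane-8α,9β-diol | C[Si](C)(C)C[C@@]1(O)[C@@]2(C)CC[C@H](O[Si](CC)(CC)CC)C(C)(C)[C@@H]2CC[C@@]1(C)O | intermediate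
16 | 3β-(triethylsilyloxy)drim-9(11)-en-8α-ol | C=C1[C@@]2(C)CC[C@H](O[Si](CC)(CC)CC)C(C)(C)[C@@H]2CC[C@@]1(C)O | intermediate
17 | 3β,8α-bis(triethylsilyloxy)drim-9(11)-ene | C=C1[C@@]2(C)CC[C@H](O[Si](CC)(CC)CC)C(C)(C)[C@@H]2CC[C@@]1(C)O[Si](CC)(CC)CC | intermediate
18 | [3β,8α-bis(triethylsilyloxy)driman-11-yl]borane | BC[C@@H]1[C@@]2(C)CC[C@H](O[Si](CC)(CC)CC)C(C)(C)[C@@H]2CC[C@@]1(C)O[Si](CC)(CC)CC | intermediate
19 | 3β,8α-bis(triethylsilyloxy)driman-11-ol | OC[C@@H]1[C@@]2(C)CC[C@H](O[Si](CC)(CC)CC)C(C)(C)[C@@H]2CC[C@@]1(C)O[Si](CC)(CC)CC | intermediate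
20 | 3β,8α-bis(triethylsilyloxy)driman-11-al | O=C[C@@H]1[C@@]2(C)CC[C@H](O[Si](CC)(CC)CC)C(C)(C)[C@@H]2CC[C@@]1(C)O[Si](CC)(CC)CC | intermediate
21 | 9β-ethenyl-3β,8α-bis(triethylsilyloxy)-11-nordrimane | C=C[C@@H]1[C@@]2(C)CC[C@H](O[Si](CC)(CC)CC)C(C)(C)[C@@H]2CC[C@@]1(C)O[Si](CC)(CC)CC | intermediate
22 | (E)-geranylacetone [(5E)-6,10-dimethylundeca-5,9-dien-2-one] | CC(=O)CC/C=C(\C)CCC=C(C)C | starting material
23 | lithium (5E)-6,10-dimethylundeca-1,5,9-trien-2-olate | [Li]OC(=C)CC/C=C(\C)CCC=C(C)C | intermediate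
24 | diethyl (5E)-6,10-dimethylundeca-1,5,9-trien-2-yl phosphate | C=C(OP(=O)(OCC)OCC)CC/C=C(\C)CCC=C(C)C | intermediate
25 | lithium acetylide of (5E)-6,10-dimethylundeca-5,9-dien-1-yne | [Li]C#CCC/C=C(\C)CCC=C(C)C | intermediate
26 | (5E)-6,10-dimethylundeca-5,9-dien-1-yne | C#CCC/C=C(\C)CCC=C(C)C | intermediate
27 | dimethyl[(1E,5E)-2,6,10-trimethylundeca-1,5,9-trien-1-yl]alane | C[Al](C)/C=C(\C)CC/C=C(\C)CCC=C(C)C | intermediate
28 | (1E,5E)-1-iodo-2,6,10-trimethylundeca-1,5,9-triene | I/C=C(\C)CC/C=C(\C)CCC=C(C)C | intermediate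
29 | (2E,6E,10E)-11-iodo-2,6,10-trimethylundeca-2,6,10-trien-1-ol | I/C=C(\C)CC/C=C(\C)CC/C=C(\C)CO | intermediate
30 | B-{2-[3β,8α-bis(triethylsilyloxy)-11-nordriman-9β-yl]ethyl}-9-borabicyclo[3.3.1]nonane | B1(CC[C@@H]2[C@@]3(C)CC[C@H](O[Si](CC)(CC)CC)C(C)(C)[C@@H]3CC[C@@]2(C)O[Si](CC)(CC)CC)C2CCCC1CCC2 | intermediate
31 | (2E,6E,10E)-13-[3β,8α-bis(triethylsilyloxy)-11-nordriman-9β-yl]-2,6,10-trimethyltrideca-2,6,10-trien-1-ol | C/C(=C\CC/C(C)=C/CC[C@@H]1[C@@]2(C)CC[C@H](O[Si](CC)(CC)CC)C(C)(C)[C@@H]2CC[C@@]1(C)O[Si](CC)(CC)CC)CC/C=C(\C)CO | intermediate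
32 | (2E,6E,10E)-13-[3β,8α-dihydroxy-11-nordriman-9β-yl]-2,6,10-trimethyltrideca-2,6,10-trien-1-ol | C/C(=C\CC/C(C)=C/CC[C@@H]1[C@@]2(C)CC[C@H](O)C(C)(C)[C@@H]2CC[C@@]1(C)O)CC/C=C(\C)CO | intermediate
33 | (2E,6E,10E)-13-[8α-hydroxy-3-oxo-11-nordriman-9β-yl]-2,6,10-trimethyltrideca-2,6,10-trienal | C/C(=C\CC/C(C)=C/CC[C@@H]1[C@@]2(C)CCC(=O)C(C)(C)[C@@H]2CC[C@@]1(C)O)CC/C=C(\C)C=O | intermediate
34 | (2E,6E,10E)-13-[(1R,2R,4aR,8aS)-2-hydroxy-2,5,5,8a-tetramethyl-6-oxodecahydronaphthalen-1-yl]-2,6,10-trimethyltrideca-2,6,10-trienoic acid | C/C(=C\CC/C(C)=C/CC[C@@H]1[C@@]2(C)CCC(=O)C(C)(C)[C@@H]2CC[C@@]1(C)O)CC/C=C(\C)C(=O)O | target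

**Step count**

Total: 20 steps. Longest linear sequence: 17 steps (steps 1–13 and 17–20, from (R)-carvone). The side-chain branch is 3 steps (14–16) and joins at step 17.

**Steps most likely to fail**

1. Step 5. Ring closure onto the aldehyde is reversible: β-scission of the cyclised alkoxy radical may outrun its reduction, or the aldehyde may be consumed by hydrosilylation or acetal formation, so that the isopropenyl group is merely hydrogenated. The fallback sets out from 10 and changes the acceptor and its oxidation level. Condensation with hydroxylamine would give the oxime F1, and dehydration with acetic anhydride the nitrile F2. Under the same iron hydride conditions the C4 radical should add 6-exo-dig to the nitrile (a known hydrogen-atom-transfer cyclisation of alkenyl nitriles), and the iminyl radical does not readily revert. The resulting N–H ketimine F3 would be hydrolysed on acidic work-up to 11-nordrim-7-ene-3,9-dione F4. NaBH4 in MeOH at low temperature should reduce the saturated C3 ketone by axial α attack in preference to the conjugated, hindered C9 enone, and the route is rejoined at 11.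

2. Step 8. The organometallic reagent may fail to add to a ketone flanked by two fully substituted carbons, or the basic medium may trigger α-ketol rearrangement of the hydroxy ketone. The fallback sets out from 12 and introduces C11 while C8 is still sp2. Wittig methylenation of the enone (Ph3P=CH2, toluene, heat) would give 3β-(triethylsilyloxy)drima-7,9(11)-diene F5. 9-BBN then NaOH/H2O2 should hydroborate only the exocyclic alkene from the α face to give the drimenol-type alcohol F6. Epoxidation with mCPBA on the α face would give the 7α,8α-epoxide F7, and LiAlH4 should open it at the secondary C7 to give the 8α,11-diol F8. Et3SiOTf/2,6-lutidine would give the tris(silyl ether) F9, and Swern conditions ((COCl)2, DMSO, Et3N) oxidise the primary triethylsilyl ether directly to the aldehyde, which rejoins the route at 20.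

3. Step 7. Oxygen transfer to the hindered tetrasubstituted lithium enolate may be slow, allowing proton quench or addition of the enolate to the sulfonimine by-product. The fallback sets out from 12 and separates reduction from oxidation. The same conjugate reduction would be followed by trapping with Me3SiCl to give the trimethylsilyl enol ether F10. Epoxidation with mCPBA (NaHCO3) on the α face and silyl migration would give the 8α-(trimethylsilyloxy) ketone F11 (Rubottom oxidation). Brief treatment with dilute aqueous HCl in THF at 0 °C removes the trimethylsilyl group and rejoins the route at 14.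

**Further compounds**

F1 | step 5 | 3-[(1S,6S)-1,3-dimethyl-2-oxo-6-(prop-1-en-2-yl)cyclohex-3-en-1-yl]propanal oxime | O=C1C(C)=CC[C@@H](C(C)=C)[C@]1(C)CCC=NO
F2 | step 5 | 3-[(1S,6S)-1,3-dimethyl-2-oxo-6-(prop-1-en-2-yl)cyclohex-3-en-1-yl]propanenitrile | O=C1C(C)=CC[C@@H](C(C)=C)[C@]1(C)CCC#N
F3 | step 5 | 3-imino-11-nordrim-7-en-9-one | O=C1[C@@]2(C)CCC(=N)C(C)(C)[C@@H]2CC=C1C
F4 | step 5 | 11-nordrim-7-ene-3,9-dione | O=C1[C@@]2(C)CCC(=O)C(C)(C)[C@@H]2CC=C1C
F5 | step 8 | 3β-(triethylsilyloxy)drima-7,9(11)-diene | C=C1[C@@]2(C)CC[C@H](O[Si](CC)(CC)CC)C(C)(C)[C@@H]2CC=C1C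
F6 | step 8 | 3β-(triethylsilyloxy)drim-7-en-11-ol | OC[C@@H]1[C@@]2(C)CC[C@H](O[Si](CC)(CC)CC)C(C)(C)[C@@H]2CC=C1C
F7 | step 8 | 7α,8α-epoxy-3β-(triethylsilyloxy)driman-11-ol | OC[C@@H]1[C@@]2(C)CC[C@H](O[Si](CC)(CC)CC)C(C)(C)[C@@H]2C[C@H]3O[C@@]13C
F8 | step 8 | 3β-(triethylsilyloxy)drimane-8α,11-diol | OC[C@@H]1[C@@]2(C)CC[C@H](O[Si](CC)(CC)CC)C(C)(C)[C@@H]2CC[C@@]1(C)O
F9 | step 8 | 3β,8α,11-tris(triethylsilyloxy)drimane | CC[Si](CC)(CC)OC[C@@H]1[C@@]2(C)CC[C@H](O[Si](CC)(CC)CC)C(C)(C)[C@@H]2CC[C@@]1(C)O[Si](CC)(CC)CC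
F10 | step 7 | 3β-(triethylsilyloxy)-9-(trimethylsilyloxy)-11-nordrim-8-ene | C[Si](C)(C)OC=1[C@@]2(C)CC[C@H](O[Si](CC)(CC)CC)C(C)(C)[C@@H]2CCC=1C
F11 | step 7 | 3β-(triethylsilyloxy)-8α-(trimethylsilyloxy)-11-nordriman-9-one | O=C1[C@@]2(C)CC[C@H](O[Si](CC)(CC)CC)C(C)(C)[C@@H]2CC[C@@]1(C)O[Si](C)(C)C
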